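**Plan**

- Retrosynthesis cuts the Cα=Cβ bond of the enone first (aldol condensation of a ring B benzaldehyde with 4-hydroxyacetophenone, ring A), then the ring B C1–CHO bond (back to an aryl bromide), then both the C–vinyl bond and one C–CH3 bond at the quaternary carbon on ring B C5 (back to an aryl methyl ketone).
- Enabling feature: in ring B (C1 enone carbon, C2 OMe, C3 OH, C4 OH, C5 CMe2–CH=CH2, C6 H) the quaternary benzylic carbon on C5 lies ortho to the C4 oxygen. C4(=O)/C5(=CMe2) can therefore exist as an ortho-quinone methide whose exocyclic carbon accepts a vinyl nucleophile.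
- Forward: no ring is formed. Ring B with its three oxygens comes from 2,3,4-trihydroxyacetophenone, whose acetyl carbon becomes the quaternary carbon. It is 4-O-methylated, 3-O-MOM protected, brominated and converted to the ortho-OBoc ketone, and MeMgBr then vinylmagnesium bromide build the 1,1-dimethylallyl group in one flask.
- The bromide is then turned into the aldehyde, the chain is joined last by Claisen–Schmidt condensation with MOM-protected 4-hydroxyacetophenone, and all MOM groups are removed together.
- Stereochemistry: there is no stereocentre; the E enone follows from thermodynamic control in the dehydration of the aldol.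

Key step: step 5

Remark on the chemistry: ring B is numbered from the enone-bearing carbon (C1) and ring A is the 4-hydroxyphenyl ketone ring; the acetophenone intermediates are numbered from the acetyl-bearing carbon.

**Route**

Step 1
Reactants: 1 2,3,4-trihydroxyacetophenone
Product: 4 1-(2,3-dihydroxy-4-methoxyphenyl)ethan-1-one, via catechol borate complex 2 (not isolated), via O-methylated borate complex 3 (not isolated)
Conditions: Na2B4O7·10H2O, NaOH, H2O, rt; Me2SO4; then HCl
Reagents that add atoms: dimethyl sulfate, COS(=O)(=O)OC
Why: Borate ester formation ties up the adjacent 2- and 3-hydroxyls, so that Williamson O-methylation by dimethyl sulfate should occur only at the free and most acidic 4-OH (para to the acetyl), and acidification then hydrolyses the borate.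

Step 2
Reactants: 4 1-(2,3-dihydroxy-4-methoxyphenyl)ethan-1-one
Product: 5 1-[2-hydroxy-4-methoxy-3-(methoxymethoxy)phenyl]ethan-1-one
Conditions: MOMCl (1.1 equiv), K2CO3, acetone, 0 °C → rt
Reagents that add atoms: chloromethyl methyl ether, COCCl
Why: The 2-OH is held in a hydrogen bond to the acetyl carbonyl, so Williamson-type alkylation under weak base should take place at the 3-OH only, as in the familiar 3,4-di-O-alkylation of 2,3,4-trihydroxyacetophenone that leaves the chelated hydroxyl free.

Step 3
Reactants: 5 1-[2-hydroxy-4-methoxy-3-(methoxymethoxy)phenyl]ethan-1-one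
Product: 6 1-[5-bromo-2-hydroxy-4-methoxy-3-(methoxymethoxy)phenyl]ethan-1-one
Conditions: NBS, MeCN, 0 °C → rt
Reagents that add atoms: N-bromosuccinimide, O=C1CCC(=O)N1Br
Why: Electrophilic aromatic bromination should go to C5, which is para to the free phenol, ortho to the methoxy group and meta to the acetyl, whereas C6 is ortho to the deactivating acetyl; NBS in MeCN is acid-free, so the MOM acetal survives.

Step 4
Reactants: 6 1-[5-bromo-2-hydroxy-4-methoxy-3-(methoxymethoxy)phenyl]ethan-1-one
Product: 7 6-acetyl-4-bromo-3-methoxy-2-(methoxymethoxy)phenyl tert-butyl carbonate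
Conditions: Boc2O, i-Pr2NEt, DMAP (cat.), THF, rt
Reagents that add atoms: di-tert-butyl dicarbonate, CC(C)(C)OC(=O)OC(=O)OC(C)(C)C
Why: DMAP-catalysed O-acylation of the phenol by Boc2O (nucleophilic catalysis) should give the aryl tert-butyl carbonate under mild base that leaves the ketone, the bromide and the MOM ether untouched.

Step 5
Reactants: 7 6-acetyl-4-bromo-3-methoxy-2-(methoxymethoxy)phenyl tert-butyl carbonate; 8 methylmagnesium bromide; 9 vinylmagnesium bromide
Product: 13 4-bromo-3-methoxy-2-(methoxymethoxy)-6-(2-methylbut-3-en-2-yl)phenol, via tertiary magnesium alkoxide 10 (not isolated), via Boc-shifted magnesium phenoxide 11 (not isolated), via ortho-quinone methide 12 (not isolated)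
Conditions: MeMgBr (1.05 equiv), THF, −78 °C; then CH2=CHMgBr (3 equiv), −78 → 0 °C; aq NH4Cl
Reagents that add atoms: methylmagnesium bromide, C[Mg]Br; vinylmagnesium bromide, C=C[Mg]Br
Why: MeMgBr adds to the ketone of 7 at −78 °C to give alkoxide 10, which on warming attacks the neighbouring carbonate through a six-membered transition state so that the Boc group moves from the phenol oxygen to the tertiary oxygen (11), and the freed phenoxide then expels tert-butyl carbonate to give ortho-quinone methide 12. Vinylmagnesium bromide, present in excess before the warming, adds to the exocyclic carbon of 12 (1,4-addition), a step driven by the return of aromaticity, so that the C–CH3 and the C–vinyl bond both end up on the same benzylic carbon. The closest known reaction type is the one-pot 1,2-addition, carbonate transfer and 1,4-addition sequence of ortho-OBoc aryl aldehydes and ketones with organometallic reagents, in which Grignard reagents add to the transient ortho-quinone methide. No ring is closed and no stereocentre arises, because the new quaternary carbon carries two identical methyl groups. The step needs chemoselectivity on three counts: the ketone should be attacked before the hindered carbonate, only one methyl group should be transferred because MeMgBr is consumed at −78 °C before the cascade is released, and conjugate addition should outrun the 1,5-hydrogen shift of 12 to an isopropenylphenol because the magnesium-bound quinone methide meets a large excess of vinyl Grignard at low temperature. The aryl bromide, the MOM acetal and the methyl ether are inert to Grignard reagents under these conditions.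

Step 6
Reactants: 13 4-bromo-3-methoxy-2-(methoxymethoxy)-6-(2-methylbut-3-en-2-yl)phenol
Product: 14 1-bromo-2-methoxy-3,4-bis(methoxymethoxy)-5-(2-methylbut-3-en-2-yl)benzene
Conditions: NaH, MOMCl, DMF, 0 °C → rt
Reagents that add atoms: chloromethyl methyl ether, COCCl
Why: Williamson etherification of the sodium phenoxide in DMF should cap even this hindered phenol, which would otherwise quench the aryllithium of the next step and deactivate the aldehyde in the condensation.

Step 7
Reactants: 14 1-bromo-2-methoxy-3,4-bis(methoxymethoxy)-5-(2-methylbut-3-en-2-yl)benzene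
Product: 17 2-methoxy-3,4-bis(methoxymethoxy)-5-(2-methylbut-3-en-2-yl)benzaldehyde, via aryllithium 15 (not isolated), via lithium hemiaminal alkoxide 16 (not isolated)
Conditions: n-BuLi, THF, −78 °C; DMF, −78 °C → rt; aq NH4Cl
Reagents that add atoms: N,N-dimethylformamide, CN(C)C=O
Why: Bromine–lithium exchange with n-BuLi at −78 °C is much faster than any deprotonation, and the aryllithium is formylated by DMF (Bouveault-type formylation) through a stable hemiaminal alkoxide that releases the aldehyde only on work-up.

Step 8
Reactants: 18 4-hydroxyacetophenone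
Product: 19 1-[4-(methoxymethoxy)phenyl]ethan-1-one
Conditions: MOMCl, K2CO3, acetone, rt
Reagents that add atoms: chloromethyl methyl ether, COCCl
Why: Williamson O-alkylation masks the acidic phenol, which would otherwise be deprotonated in the condensation and lower the reactivity of the ketone enolate.

Step 9
Reactants: 17 2-methoxy-3,4-bis(methoxymethoxy)-5-(2-methylbut-3-en-2-yl)benzaldehyde; 19 1-[4-(methoxymethoxy)phenyl]ethan-1-one
Product: 21 (E)-3-[2-methoxy-3,4-bis(methoxymethoxy)-5-(2-methylbut-3-en-2-yl)phenyl]-1-[4-(methoxymethoxy)phenyl]prop-2-en-1-one, via aldol adduct 20 (not isolated)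
Conditions: KOH, EtOH/H2O, rt
Reagents that add atoms: none
Why: In this Claisen–Schmidt condensation the enolate of 19 adds to the non-enolisable aldehyde 17 and aldol 20 loses water by E1cB elimination to the conjugated enone, whose E geometry is thermodynamically favoured; MOM ethers are stable to hydroxide.

Step 10
Reactants: 21 (E)-3-[2-methoxy-3,4-bis(methoxymethoxy)-5-(2-methylbut-3-en-2-yl)phenyl]-1-[4-(methoxymethoxy)phenyl]prop-2-en-1-one
Product: 22 (E)-3-[3,4-dihydroxy-2-methoxy-5-(2-methylbut-3-en-2-yl)phenyl]-1-(4-hydroxyphenyl)prop-2-en-1-one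
Conditions: HCl (3 M aq), MeOH, rt → 40 °C, under argon
Reagents that add atoms: none
Why: Acid-catalysed transacetalisation in methanol should cleave the three aryl MOM acetals, while the monosubstituted alkene of the dimethylallyl group is too weakly basic to be protonated under these mild conditions and the enone is acid-stable.

**Compound list**

1 | 2,3,4-trihydroxyacetophenone | CC(=O)c1ccc(O)c(O)c1O | starting material
2 | sodium dihydroxyborate complex spanning O-2 and O-3 of 1 (not isolated; drawn with the 4-OH protonated) | CC(=O)c1ccc(O)c2O[B-](O)(O)Oc12.[Na+] | intermediate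
3 | sodium dihydroxyborate complex spanning O-2 and O-3 of 4 (not isolated) | CC(=O)c1ccc(OC)c2O[B-](O)(O)Oc12.[Na+] | intermediate
4 | 1-(2,3-dihydroxy-4-methoxyphenyl)ethan-1-one | CC(=O)c1ccc(OC)c(O)c1O | intermediate
5 | 1-[2-hydroxy-4-methoxy-3-(methoxymethoxy)phenyl]ethan-1-one | CC(=O)c1ccc(OC)c(OCOC)c1O | intermediate
6 | 1-[5-bromo-2-hydroxy-4-methoxy-3-(methoxymethoxy)phenyl]ethan-1-one | CC(=O)c1cc(Br)c(OC)c(OCOC)c1O | intermediate
7 | 6-acetyl-4-bromo-3-methoxy-2-(methoxymethoxy)phenyl tert-butyl carbonate | CC(=O)c1cc(Br)c(OC)c(OCOC)c1OC(=O)OC(C)(C)C | intermediate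
8 | methylmagnesium bromide | C[Mg]Br | starting material
9 | vinylmagnesium bromide | C=C[Mg]Br | starting material
10 | bromomagnesium 2-[5-bromo-2-(tert-butoxycarbonyloxy)-4-methoxy-3-(methoxymethoxy)phenyl]propan-2-olate (not isolated) | CC(C)(O[Mg]Br)c1cc(Br)c(OC)c(OCOC)c1OC(=O)OC(C)(C)C | intermediate
11 | bromomagnesium 4-bromo-6-[2-(tert-butoxycarbonyloxy)propan-2-yl]-3-methoxy-2-(methoxymethoxy)phenolate (not isolated) | CC(C)(OC(=O)OC(C)(C)C)c1cc(Br)c(OC)c(OCOC)c1O[Mg]Br | intermediate
12 | 4-bromo-3-methoxy-2-(methoxymethoxy)-6-(propan-2-ylidene)cyclohexa-2,4-dien-1-one (ortho-quinone methide, not isolated) | CC(C)=C1C=C(Br)C(OC)=C(OCOC)C1=O | intermediate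
13 | 4-bromo-3-methoxy-2-(methoxymethoxy)-6-(2-methylbut-3-en-2-yl)phenol | C=CC(C)(C)c1cc(Br)c(OC)c(OCOC)c1O | intermediate
14 | 1-bromo-2-methoxy-3,4-bis(methoxymethoxy)-5-(2-methylbut-3-en-2-yl)benzene | C=CC(C)(C)c1cc(Br)c(OC)c(OCOC)c1OCOC | intermediate
15 | [2-methoxy-3,4-bis(methoxymethoxy)-5-(2-methylbut-3-en-2-yl)phenyl]lithium (not isolated) | C=CC(C)(C)c1cc([Li])c(OC)c(OCOC)c1OCOC | intermediate
16 | lithium (dimethylamino)[2-methoxy-3,4-bis(methoxymethoxy)-5-(2-methylbut-3-en-2-yl)phenyl]methanolate (racemic, not isolated) | C=CC(C)(C)c1cc(C(O[Li])N(C)C)c(OC)c(OCOC)c1OCOC | intermediate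
17 | 2-methoxy-3,4-bis(methoxymethoxy)-5-(2-methylbut-3-en-2-yl)benzaldehyde | C=CC(C)(C)c1cc(C=O)c(OC)c(OCOC)c1OCOC | intermediate
18 | 4-hydroxyacetophenone | CC(=O)c1ccc(O)cc1 | starting material
19 | 1-[4-(methoxymethoxy)phenyl]ethan-1-one | CC(=O)c1ccc(OCOC)cc1 | intermediate
20 | 3-hydroxy-3-[2-methoxy-3,4-bis(methoxymethoxy)-5-(2-methylbut-3-en-2-yl)phenyl]-1-[4-(methoxymethoxy)phenyl]propan-1-one (racemic, not isolated) | C=CC(C)(C)c1cc(C(O)CC(=O)c2ccc(OCOC)cc2)c(OC)c(OCOC)c1OCOC | intermediate
21 | (E)-3-[2-methoxy-3,4-bis(methoxymethoxy)-5-(2-methylbut-3-en-2-yl)phenyl]-1-[4-(methoxymethoxy)phenyl]prop-2-en-1-one | C=CC(C)(C)c1cc(/C=C/C(=O)c2ccc(OCOC)cc2)c(OC)c(OCOC)c1OCOC | intermediate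
22 | (E)-3-[3,4-dihydroxy-2-methoxy-5-(2-methylbut-3-en-2-yl)phenyl]-1-(4-hydroxyphenyl)prop-2-en-1-one | C=CC(C)(C)c1cc(/C=C/C(=O)c2ccc(O)cc2)c(OC)c(O)c1O | target

**Step count and risks**

Total step count: 10. Longest linear sequence: 9 steps (steps 1 to 7, 9 and 10); step 8 is a one-step side branch.

Steps most likely to fail:

1. Step 5. The quinone methide may tautomerise by 1,5-hydrogen shift, or be deprotonated at a methyl group by the Grignard reagent, before the vinyl group adds. The carbonate shift may also start while MeMgBr is still present, so that a second methyl group is transferred. The fallback builds the quaternary carbon without a quinone methide, by homologation of the ketone and olefination, setting out from 6 and returning at 14. O-Methoxymethylation of 6 (NaH, MOMCl, DMF) should give 1-[5-bromo-4-methoxy-2,3-bis(methoxymethoxy)phenyl]ethan-1-one F1. Wittig reaction with Ph3P=CHOMe (from (methoxymethyl)triphenylphosphonium chloride and KOtBu, THF) should give the methyl enol ether 1-bromo-2-methoxy-5-(1-methoxyprop-1-en-2-yl)-3,4-bis(methoxymethoxy)benzene F2, whose alkene geometry is of no consequence. Hg(OAc)2 in aqueous THF followed by KI should unmask it under near-neutral conditions, which spare the aryl MOM ethers, to 2-[5-bromo-4-methoxy-2,3-bis(methoxymethoxy)phenyl]propanal F3 (racemic). C-Methylation of its potassium enolate (KOtBu, MeI, THF, 0 °C) should give 2-[5-bromo-4-methoxy-2,3-bis(methoxymethoxy)phenyl]-2-methylpropanal F4. Wittig methylenation (Ph3P=CH2, THF) then converts the aldehyde into the vinyl group and gives 14.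

2. Step 2. Alkylation may also reach the chelated 2-hydroxyl, giving double protection, or the mono-alkylation may stop short and leave mixtures. The fallback protects both hydroxyls and then frees one, setting out from 4 and returning at 5. Exhaustive methoxymethylation of 4 (NaH, MOMCl, DMF) should give 1-[4-methoxy-2,3-bis(methoxymethoxy)phenyl]ethan-1-one F5. The MOM group ortho to the acetyl, the one activated by chelation to the carbonyl, would then be cleaved selectively (catalytic I2 in MeOH, rt) to give 5.

3. Step 9. With the electron-rich, ortho-substituted aldehyde the aldol addition may lie on the side of the reactants and the dehydration may be slow, so that the condensation stalls and long exposure to hydroxide erodes the partners. The fallback separates bond formation from elimination, setting out from 17 and 19 and returning at 21. Ketone 19 is deprotonated with LiN(i-Pr)2 (THF, −78 °C) and 17 is added; the lithium aldolate is quenched cold and aldol 20 is isolated. MsCl and Et3N (CH2Cl2, 0 °C) should give 1-[2-methoxy-3,4-bis(methoxymethoxy)-5-(2-methylbut-3-en-2-yl)phenyl]-3-[4-(methoxymethoxy)phenyl]-3-oxopropyl methanesulfonate F6 (racemic). DBU then eliminates methanesulfonate (E1cB) to give the E enone 21.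

Further compounds
F1 | step 5 | 1-[5-bromo-4-methoxy-2,3-bis(methoxymethoxy)phenyl]ethan-1-one | CC(=O)c1cc(Br)c(OC)c(OCOC)c1OCOC
F2 | step 5 | 1-bromo-2-methoxy-5-(1-methoxyprop-1-en-2-yl)-3,4-bis(methoxymethoxy)benzene (E/Z mixture) | COC=C(C)c1cc(Br)c(OC)c(OCOC)c1OCOC
F3 | step 5 | 2-[5-bromo-4-methoxy-2,3-bis(methoxymethoxy)phenyl]propanal (racemic) | CC(C=O)c1cc(Br)c(OC)c(OCOC)c1OCOC
F4 | step 5 | 2-[5-bromo-4-methoxy-2,3-bis(methoxymethoxy)phenyl]-2-methylpropanal | CC(C)(C=O)c1cc(Br)c(OC)c(OCOC)c1OCOC
F5 | step 2 | 1-[4-methoxy-2,3-bis(methoxymethoxy)phenyl]ethan-1-one | CC(=O)c1ccc(OC)c(OCOC)c1OCOC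
F6 | step 9 | 1-[2-methoxy-3,4-bis(methoxymethoxy)-5-(2-methylbut-3-en-2-yl)phenyl]-3-[4-(methoxymethoxy)phenyl]-3-oxopropyl methanesulfonate (racemic) | C=CC(C)(C)c1cc(C(CC(=O)c2ccc(OCOC)cc2)OS(C)(=O)=O)c(OC)c(OCOC)c1OCOC
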